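The green run's activity fell from 24.9 /M/min over its readings from 1.00 min to 3.00 min to 11.0 /M/min over those from 3.00 min to 5.00 min. By activity I mean the rate of target divided by [reagent] and by the gap, which is the charge less starting material and target and stands for an intermediate.

in all of them: free catalyst 0.20 mM; added ligand 0.12 mM
- violet: starting material 0.10 M; reagent 0.11 M; second catalyst 0.13 mM; run made earlier
- blue: starting material 0.10 M; reagent 0.074 M; second catalyst 0.13 mM; run made earlier
- green: starting material 0.10 M; reagent 0.17 M; second catalyst 0.13 mM; run made earlier
- amber: starting material 0.10 M; reagent 0.11 M; second catalyst 0.065 mM; run made earlier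
- Monday's: starting material 0.10 M; reagent 0.110 M; second catalyst 0.13 mM; everything together at the start; time 8.0 min
- Tuesday's: starting material 0.10 M; reagent 0.110 M (fed, over 5.0 min); second catalyst 0.13 mM; all else is in the flask from the start; the feed brings no volume worth counting; time 8.0 min
- Friday's: starting material 0.10 M (fed, over 5.0 min); reagent 0.110 M; second catalyst 0.13 mM; all else is in the flask from the start; the feed brings no volume worth counting; time 8.0 min

- violet (time / min: target / %, starting material / %): 0.667: 24.7, 69.8; 1.50: 48.4, 43.7; 3.00: 72.6, 19.0; 5.00: 85.9, 6.0
- blue (time / min: target / %, starting material / %): 1.00: 32.3, 57.4; 3.00: 65.8, 19.2; 5.00: 73.3, 6.3; 8.00: 74.1, 1.3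
- green (time / min: target / %, starting material / %): 1.00: 36.3, 58.4; 3.00: 73.0, 19.5; 5.00: 87.1, 6.2; 8.00: 93.4, 1.1
- amber (time / min: target / %, starting material / %): 2.00: 50.3, 33.7; 4.00: 73.7, 11.3; 6.00: 83.9, 3.6; 8.00: 88.5, 2.2

(readings scatter by 0.5 percentage points)



- the best flask by amount of target, in percent of the starting material charged; "all alike" if 1.5 percentage points covers them all (Monday's / Tuesday's / Friday's / all alike)
- amount of target at the end, in percent of the starting material charged, Monday's
- amount of target at the end, in percent of the starting material charged, Tuesday's
- amount of target at the end, in percent of the starting material charged, Friday's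

Over the same later times the blue run still showed 47.6 /M/min, more than green, at a [reagent] of 0.00445 M. So I read the second catalyst as dying pseudo-first-order in [reagent]. Green's decline then gave, as a reading with the scatter of its readings, a mean life of second catalyst at [reagent] = 0.110 M, scaling inversely with [reagent], of 2.17 min.

In Friday's the reagent starts at its charge, so a first pass, holding [reagent] there, put the second catalyst still alive at the feed's end at an estimated 10.0%, the life being shorter than the 5.0 min feed. Tuesday's feed brings 0.0220 M/min, less than early violet's 0.0370 M/min of target, so I expected low [reagent] there. I committed to Tuesday's above Monday's above Friday's.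

The forecast chose Monday's: 91.5% for Monday's, 86% for Tuesday's, 83% for Friday's, holding that “the second step's rate constant falls in step with starting material”.

The flasks gave 93.8% in Monday's, 97.2% in Tuesday's and 73.5% in Friday's, so Tuesday's was best.

    second catalyst + added ligand ⇌ idle complex, settled at all times (K = 26400 /M)
    reagent + second catalyst → spent catalyst (k = 0.204 /M/s)
    reagent + second catalyst + intermediate → second catalyst + target (k = 31400 /M²/s)
    starting material + free catalyst → free catalyst + intermediate (k = 45.8 /M/s)

Going round once more for Friday's, I averaged [reagent] between the charge and the 56.0% of it standing at the feed's end, which made the life 2.79 min, still shorter than the feed, and the live share 16.7%. At that moment Friday's held 17.1% of its second catalyst as free second catalyst and idle complex, and Tuesday's 77.6%. For the neighbour of Friday's charged with 0.44 M of reagent, my reckoning at that charge gives a life of 0.542 min, 10.8% of the feed; that flask ended with 22.5% target and 70.9% intermediate.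

The earlier runs and the new flask were computed with constants of no real substance.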